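**Plan**

- Cuts: ring A at the two bonds from its adjacent C–O carbons to their outer neighbours (C–cyclopentyl and C–CH2Ar), giving vinylene carbonate and an acyclic diene; then the CH2–aryl bond to ring B; then the diene C=C bonds.
- Enabling feature: in ring A the two C–OH carbons are adjacent, and the other four ring atoms (C–cyclopentyl, CH, C–CH3, C–CH2Ar) form a contiguous 1,3,4-trisubstituted buta-1,3-diene.
- Forward: camphoric acid to cyclopentyl aldehyde 7 (steps 1–5); 7 to dienyl carbonate 11 (steps 6–8); 7 to ring B boronate 20 by a first Diels–Alder/aromatisation, methylation and C–H borylation (steps 9–14).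
- Allyl–aryl coupling joins 11 and 20 to diene 21 (step 15); the Diels–Alder reaction with vinylene carbonate closes ring A (step 16); hydrolysis, oxidation to the catechol and demethylation follow (steps 17–19).
- Stereochemistry: both quaternary centres are C1 of (1S,3R)-camphoric acid, carried through unchanged; every other sp3 centre made on the way is erased on aromatisation.

Key step: step 16

Remark: cycloadducts 15 and 22 and diols 16 and 23 are carried forward as diastereomer mixtures at the new ring carbons, because all of these centres become sp2 on aromatisation.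
Remark: the quaternary carbon reads S when it bears an aryl, carbonyl or CH2OH group and R when it bears an alkenyl or ring CH group; this is a change of CIP priority only, the spatial arrangement is the same throughout.

**Route**

Step 1
Reactants: 1 (1S,3R)-camphoric acid
Product: 2 dimethyl (1S,3R)-1,2,2-trimethylcyclopentane-1,3-dicarboxylate
Conditions: MeI, K2CO3, DMF, rt
Reagents that add atoms: iodomethane, CI
Why: Carboxylate O-alkylation (SN2 on MeI) esterifies both acids, including the hindered tertiary one that resists Fischer esterification, and touches no stereocentre.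

Step 2
Reactants: 2 dimethyl (1S,3R)-1,2,2-trimethylcyclopentane-1,3-dicarboxylate
Product: 3 (1R,3S)-3-(methoxycarbonyl)-2,2,3-trimethylcyclopentane-1-carboxylic acid (tertiary ester kept; acid on the CH carbon free)
Conditions: KOH (1.05 equiv), MeOH–H2O, reflux; then aq. HCl
Reagents that add atoms: potassium hydroxide, [K+].[OH-]
Why: Saponification is far faster at the secondary ester than at the tertiary ester flanked by two quaternary carbons, so one equivalent of hydroxide should free only the carboxyl on the CH carbon, and any epimerisation at that CH is irrelevant because the centre is removed in step 3.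

Step 3
Reactants: 3 (1R,3S)-3-(methoxycarbonyl)-2,2,3-trimethylcyclopentane-1-carboxylic acid
Product: 5 methyl (1S)-1,2,2-trimethylcyclopentane-1-carboxylate, via Barton ester 4 (not isolated)
Conditions: 1-hydroxypyridine-2(1H)-thione, DCC, DMAP (cat.), CH2Cl2, 0 °C to rt, dark; then t-BuSH, PhMe, hν (tungsten lamp), rt
Reagents that add atoms: none
Why: Barton reductive decarboxylation, in which the thiohydroxamate ester fragments in a radical chain to CO2 and a secondary cyclopentyl radical that takes hydrogen from the thiol, leaving the quaternary stereocentre untouched.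

Step 4
Reactants: 5 methyl (1S)-1,2,2-trimethylcyclopentane-1-carboxylate
Product: 6 [(1S)-1,2,2-trimethylcyclopentyl]methanol
Conditions: LiAlH4, Et2O, 0 °C to reflux
Reagents that add atoms: none
Why: LiAlH4 reduces even neopentyl-type esters cleanly to the primary alcohol.

Step 5
Reactants: 6 [(1S)-1,2,2-trimethylcyclopentyl]methanol
Product: 7 (1S)-1,2,2-trimethylcyclopentane-1-carbaldehyde
Conditions: Dess–Martin periodinane, CH2Cl2, 0 °C to rt
Reagents that add atoms: none
Why: Dess–Martin oxidation of a primary neopentyl alcohol stops at the aldehyde, which has no α-hydrogen and so can neither enolise nor epimerise.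

Step 6
Reactants: 7 (1S)-1,2,2-trimethylcyclopentane-1-carbaldehyde; 8 triethyl 3-methyl-4-phosphonocrotonate
Product: 9 ethyl (2E,4E)-3-methyl-5-[(1R)-1,2,2-trimethylcyclopentyl]penta-2,4-dienoate
Conditions: 8, LiN(SiMe3)2, THF, −78 °C; then 7, −78 °C to rt; aq. NH4Cl
Reagents that add atoms: none
Why: Vinylogous Horner–Wadsworth–Emmons olefination builds the new 4,5-double bond E and should favour the 2E isomer because the phosphonate anion equilibrates, the minor 2Z isomer being removed by chromatography here or after step 7.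

Step 7
Reactants: 9 ethyl (2E,4E)-3-methyl-5-[(1R)-1,2,2-trimethylcyclopentyl]penta-2,4-dienoate
Product: 10 (2E,4E)-3-methyl-5-[(1R)-1,2,2-trimethylcyclopentyl]penta-2,4-dien-1-ol
Conditions: i-Bu2AlH, CH2Cl2, −78 to 0 °C; aq. potassium sodium tartrate
Reagents that add atoms: none
Why: i-Bu2AlH effects 1,2-reduction of the dienoate to the allylic alcohol at low temperature without disturbing the double-bond geometry.

Step 8
Reactants: 10 (2E,4E)-3-methyl-5-[(1R)-1,2,2-trimethylcyclopentyl]penta-2,4-dien-1-ol
Product: 11 methyl (2E,4E)-3-methyl-5-[(1R)-1,2,2-trimethylcyclopentyl]penta-2,4-dien-1-yl carbonate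
Conditions: ClCO2Me, pyridine, CH2Cl2, 0 °C
Reagents that add atoms: methyl chloroformate, COC(=O)Cl
Why: Acylation of the primary allylic alcohol gives a bench-stable carbonate that ionises readily with zerovalent palladium, which avoids a labile dienyl halide.

Step 9
Reactants: 7 (1S)-1,2,2-trimethylcyclopentane-1-carbaldehyde; 12 diethyl allylphosphonate
Product: 13 (1R)-1-[(1E)-buta-1,3-dien-1-yl]-1,2,2-trimethylcyclopentane
Conditions: 12, n-BuLi, THF, −78 °C; then 7; then HMPA, −78 °C to rt; aq. NH4Cl
Reagents that add atoms: none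
Why: Horner–Wadsworth–Emmons-type olefination with lithiated allylphosphonate, in which HMPA drives the elimination and the E-1-substituted butadiene is the expected isomer, any Z-diene being inert in step 10 and removed there.

Step 10
Reactants: 13 (1R)-1-[(1E)-buta-1,3-dien-1-yl]-1,2,2-trimethylcyclopentane; 14 vinylene carbonate
Product: 15 4-[(1R)-1,2,2-trimethylcyclopentyl]-3a,4,7,7a-tetrahydro-1,3-benzodioxol-2-one (cis-fused carbonate; diastereomer mixture at the new ring carbons)
Conditions: 14 (5 equiv), BHT (cat.), PhMe, sealed tube, 175 °C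
Reagents that add atoms: none
Why: Thermal Diels–Alder reaction of an E-1-alkylbuta-1,3-diene with vinylene carbonate is a known reaction type that gives the cis-fused carbonate, and the new stereocentres are left as a mixture because they vanish in step 12.

Step 11
Reactants: 15 4-[(1R)-1,2,2-trimethylcyclopentyl]-3a,4,7,7a-tetrahydro-1,3-benzodioxol-2-one
Product: 16 3-[(1R)-1,2,2-trimethylcyclopentyl]cyclohex-4-ene-1,2-diol (cis-diol; diastereomer mixture)
Conditions: K2CO3 (cat.), MeOH, rt
Reagents that add atoms: none
Why: Base-catalysed transesterification of the five-membered cyclic carbonate with methanol releases the cis-diol and volatile dimethyl carbonate.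

Step 12
Reactants: 16 3-[(1R)-1,2,2-trimethylcyclopentyl]cyclohex-4-ene-1,2-diol
Product: 18 3-[(1S)-1,2,2-trimethylcyclopentyl]benzene-1,2-diol, via ene-dione 17 (not isolated)
Conditions: (CF3CO)2O, DMSO, CH2Cl2, −60 °C; then Et3N, −60 °C to rt
Reagents that add atoms: none
Why: Swern-type oxidation with trifluoroacetic anhydride-activated DMSO converts the vicinal diol into the 1,2-dione without C–C cleavage, and the dione enolises twice under the basic conditions to the aromatic catechol.

Step 13
Reactants: 18 3-[(1S)-1,2,2-trimethylcyclopentyl]benzene-1,2-diol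
Product: 19 1,2-dimethoxy-3-[(1S)-1,2,2-trimethylcyclopentyl]benzene
Conditions: MeI, K2CO3, DMF, 50 °C
Reagents that add atoms: iodomethane, CI
Why: Williamson methylation of both phenols gives ethers that survive borylation, palladium catalysis and 180 °C and that BBr3 removes at the end.

Step 14
Reactants: 19 1,2-dimethoxy-3-[(1S)-1,2,2-trimethylcyclopentyl]benzene
Product: 20 2-{3,4-dimethoxy-5-[(1S)-1,2,2-trimethylcyclopentyl]phenyl}-4,4,5,5-tetramethyl-1,3,2-dioxaborolane
Conditions: B2pin2, [Ir(OMe)(cod)]2 (cat.), 4,4′-di-tert-butyl-2,2′-bipyridine (cat.), THF, 80 °C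
Reagents that add atoms: bis(pinacolato)diboron, CC1(C)OB(OC1(C)C)B1OC(C)(C)C(C)(C)O1
Why: Iridium-catalysed C–H borylation is governed by sterics, so in this 1,2,3-trisubstituted arene the only C–H without an ortho substituent (C5, para to the inner methoxy group) should be borylated.

Step 15
Reactants: 11 methyl (2E,4E)-3-methyl-5-[(1R)-1,2,2-trimethylcyclopentyl]penta-2,4-dien-1-yl carbonate; 20 2-{3,4-dimethoxy-5-[(1S)-1,2,2-trimethylcyclopentyl]phenyl}-4,4,5,5-tetramethyl-1,3,2-dioxaborolane
Product: 21 1,2-dimethoxy-5-{(2E,4E)-3-methyl-5-[(1R)-1,2,2-trimethylcyclopentyl]penta-2,4-dien-1-yl}-3-[(1S)-1,2,2-trimethylcyclopentyl]benzene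
Conditions: Pd(PPh3)4 (cat.), THF, 60 °C (no added base)
Reagents that add atoms: none
Why: Allyl–aryl Suzuki–Miyaura coupling, in which zerovalent palladium ionises the carbonate with loss of CO2, the methoxide left on palladium activates the boronate for transmetalation, and reductive elimination at the unhindered CH2 terminus should give the linear conjugated E,E-diene.

Step 16
Reactants: 21 1,2-dimethoxy-5-{(2E,4E)-3-methyl-5-[(1R)-1,2,2-trimethylcyclopentyl]penta-2,4-dien-1-yl}-3-[(1S)-1,2,2-trimethylcyclopentyl]benzene; 14 vinylene carbonate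
Product: 22 4-{3,4-dimethoxy-5-[(1S)-1,2,2-trimethylcyclopentyl]benzyl}-5-methyl-7-[(1R)-1,2,2-trimethylcyclopentyl]-3a,4,7,7a-tetrahydro-1,3-benzodioxol-2-one (cis-fused carbonate; diastereomer mixture at the four new ring carbons)
Conditions: 14 (excess, neat), BHT (cat.), sealed tube, 180 °C
Reagents that add atoms: none
Why: A concerted, thermally allowed suprafacial [4+2] cycloaddition (Diels–Alder) bonds each diene terminus, the cyclopentyl-bearing CH and the benzyl-bearing CH, to one carbon of vinylene carbonate, so two C–C bonds form at once. The closest known reaction type is the thermal Diels–Alder reaction of vinylene carbonate with alkyl-substituted buta-1,3-dienes at 160–200 °C, used on the simpler diene in step 10. The six-membered carbocycle that becomes ring A is closed by intermolecular [4+2] annulation of four diene carbons with two dienophile carbons, cis-fused to the carbonate ring brought in by the dienophile. Four sp3 centres arise, for which suprafacial addition fixes the cis relation of the two C–O bonds and of the cyclopentyl and benzyl groups, while endo/exo and facial selectivity are uncontrolled and need not be controlled because all four centres become sp2 in step 18. The step needs only reactivity and chemoselectivity, secured by the E,E geometry, which puts hydrogen at both inside positions so that the s-cis conformer is reachable and the 1,5-hydrogen shift is closed off, by the symmetric dienophile, which removes any regiochemical question, and by excess dienophile with a radical inhibitor against its polymerisation. Both quaternary stereocentres lie outside the reacting π-system and carry no hydrogen, so they cannot be affected.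

Step 17
Reactants: 22 4-{3,4-dimethoxy-5-[(1S)-1,2,2-trimethylcyclopentyl]benzyl}-5-methyl-7-[(1R)-1,2,2-trimethylcyclopentyl]-3a,4,7,7a-tetrahydro-1,3-benzodioxol-2-one
Product: 23 3-{3,4-dimethoxy-5-[(1S)-1,2,2-trimethylcyclopentyl]benzyl}-4-methyl-6-[(1R)-1,2,2-trimethylcyclopentyl]cyclohex-4-ene-1,2-diol (cis-diol; diastereomer mixture)
Conditions: K2CO3 (cat.), MeOH–THF, rt
Reagents that add atoms: none
Why: Base-catalysed methanolysis of the cyclic carbonate frees the cis-diol while the aryl methyl ethers are inert.

Step 18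
Reactants: 23 3-{3,4-dimethoxy-5-[(1S)-1,2,2-trimethylcyclopentyl]benzyl}-4-methyl-6-[(1R)-1,2,2-trimethylcyclopentyl]cyclohex-4-ene-1,2-diol
Product: 25 3-{3,4-dimethoxy-5-[(1S)-1,2,2-trimethylcyclopentyl]benzyl}-4-methyl-6-[(1S)-1,2,2-trimethylcyclopentyl]benzene-1,2-diol, via ene-dione 24 (not isolated)
Conditions: (CF3CO)2O, DMSO, CH2Cl2, −60 °C; then Et3N, −60 °C to rt
Reagents that add atoms: none
Why: Swern-type double oxidation of the cis-diol gives the 1,2-dione, which tautomerises by two enolisations to the fully substituted catechol of ring A and so erases the four transient stereocentres, the veratrole ring and the quaternary centres being inert at low temperature.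

Step 19
Reactants: 25 3-{3,4-dimethoxy-5-[(1S)-1,2,2-trimethylcyclopentyl]benzyl}-4-methyl-6-[(1S)-1,2,2-trimethylcyclopentyl]benzene-1,2-diol
Product: 26 3-{3,4-dihydroxy-5-[(1S)-1,2,2-trimethylcyclopentyl]benzyl}-4-methyl-6-[(1S)-1,2,2-trimethylcyclopentyl]benzene-1,2-diol (CNP0137546.1)
Conditions: BBr3, CH2Cl2, −78 °C to rt; then H2O
Reagents that add atoms: none
Why: BBr3 cleaves both aryl methyl ethers through bromoborane complexes, a standard final step for hindered catechol ethers, the ring A catechol being held as a borate until aqueous work-up.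

**Compound list**

1 | (1S,3R)-camphoric acid | OC(=O)[C@@]1(C)CC[C@@H](C(=O)O)C1(C)C | starting material
2 | dimethyl (1S,3R)-1,2,2-trimethylcyclopentane-1,3-dicarboxylate | COC(=O)[C@@]1(C)CC[C@@H](C(=O)OC)C1(C)C | intermediate
3 | (1R,3S)-3-(methoxycarbonyl)-2,2,3-trimethylcyclopentane-1-carboxylic acid | COC(=O)[C@@]1(C)CC[C@@H](C(=O)O)C1(C)C | intermediate
4 | Barton ester of 3 (2-thioxopyridin-1(2H)-yl ester) | COC(=O)[C@@]1(C)CC[C@@H](C(=O)On2ccccc2=S)C1(C)C | intermediate
5 | methyl (1S)-1,2,2-trimethylcyclopentane-1-carboxylate | COC(=O)[C@@]1(C)CCCC1(C)C | intermediate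
6 | [(1S)-1,2,2-trimethylcyclopentyl]methanol | OC[C@@]1(C)CCCC1(C)C | intermediate
7 | (1S)-1,2,2-trimethylcyclopentane-1-carbaldehyde | O=C[C@@]1(C)CCCC1(C)C | intermediate
8 | triethyl 3-methyl-4-phosphonocrotonate (E/Z mixture as sold) | CCOC(=O)C=C(C)CP(=O)(OCC)OCC | starting material
9 | ethyl (2E,4E)-3-methyl-5-[(1R)-1,2,2-trimethylcyclopentyl]penta-2,4-dienoate | CCOC(=O)/C=C(C)/C=C/[C@@]1(C)CCCC1(C)C | intermediate
10 | (2E,4E)-3-methyl-5-[(1R)-1,2,2-trimethylcyclopentyl]penta-2,4-dien-1-ol | OC/C=C(C)/C=C/[C@@]1(C)CCCC1(C)C | intermediate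
11 | methyl (2E,4E)-3-methyl-5-[(1R)-1,2,2-trimethylcyclopentyl]penta-2,4-dien-1-yl carbonate | COC(=O)OC/C=C(C)/C=C/[C@@]1(C)CCCC1(C)C | intermediate
12 | diethyl allylphosphonate | C=CCP(=O)(OCC)OCC | starting material
13 | (1R)-1-[(1E)-buta-1,3-dien-1-yl]-1,2,2-trimethylcyclopentane | C=C/C=C/[C@@]1(C)CCCC1(C)C | intermediate
14 | vinylene carbonate (1,3-dioxol-2-one) | O=C1OC=CO1 | starting material
15 | 4-[(1R)-1,2,2-trimethylcyclopentyl]-3a,4,7,7a-tetrahydro-1,3-benzodioxol-2-one (cis-fused; diastereomer mixture) | O=C1OC2CC=CC([C@@]3(C)CCCC3(C)C)C2O1 | intermediate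
16 | 3-[(1R)-1,2,2-trimethylcyclopentyl]cyclohex-4-ene-1,2-diol (cis-diol; diastereomer mixture) | OC1CC=CC([C@@]2(C)CCCC2(C)C)C1O | intermediate
17 | 3-[(1R)-1,2,2-trimethylcyclopentyl]cyclohex-4-ene-1,2-dione | O=C1CC=CC([C@@]2(C)CCCC2(C)C)C1=O | intermediate
18 | 3-[(1S)-1,2,2-trimethylcyclopentyl]benzene-1,2-diol | Oc1cccc([C@@]2(C)CCCC2(C)C)c1O | intermediate
19 | 1,2-dimethoxy-3-[(1S)-1,2,2-trimethylcyclopentyl]benzene | COc1cccc([C@@]2(C)CCCC2(C)C)c1OC | intermediate
20 | 2-{3,4-dimethoxy-5-[(1S)-1,2,2-trimethylcyclopentyl]phenyl}-4,4,5,5-tetramethyl-1,3,2-dioxaborolane | COc1cc(B2OC(C)(C)C(C)(C)O2)cc([C@@]3(C)CCCC3(C)C)c1OC | intermediate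
21 | 1,2-dimethoxy-5-{(2E,4E)-3-methyl-5-[(1R)-1,2,2-trimethylcyclopentyl]penta-2,4-dien-1-yl}-3-[(1S)-1,2,2-trimethylcyclopentyl]benzene | COc1cc(C/C=C(C)/C=C/[C@@]2(C)CCCC2(C)C)cc([C@@]3(C)CCCC3(C)C)c1OC | intermediate
22 | 4-{3,4-dimethoxy-5-[(1S)-1,2,2-trimethylcyclopentyl]benzyl}-5-methyl-7-[(1R)-1,2,2-trimethylcyclopentyl]-3a,4,7,7a-tetrahydro-1,3-benzodioxol-2-one (cis-fused; diastereomer mixture) | COc1cc(CC2C(C)=CC([C@@]4(C)CCCC4(C)C)C3OC(=O)OC23)cc([C@@]5(C)CCCC5(C)C)c1OC | intermediate
23 | 3-{3,4-dimethoxy-5-[(1S)-1,2,2-trimethylcyclopentyl]benzyl}-4-methyl-6-[(1R)-1,2,2-trimethylcyclopentyl]cyclohex-4-ene-1,2-diol (cis-diol; diastereomer mixture) | COc1cc(CC2C(C)=CC([C@@]4(C)CCCC4(C)C)C(O)C2O)cc([C@@]5(C)CCCC5(C)C)c1OC | intermediate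
24 | 3-{3,4-dimethoxy-5-[(1S)-1,2,2-trimethylcyclopentyl]benzyl}-4-methyl-6-[(1R)-1,2,2-trimethylcyclopentyl]cyclohex-4-ene-1,2-dione | COc1cc(CC2C(C)=CC([C@@]4(C)CCCC4(C)C)C(=O)C2=O)cc([C@@]5(C)CCCC5(C)C)c1OC | intermediate
25 | 3-{3,4-dimethoxy-5-[(1S)-1,2,2-trimethylcyclopentyl]benzyl}-4-methyl-6-[(1S)-1,2,2-trimethylcyclopentyl]benzene-1,2-diol | COc1cc(Cc2c(C)cc([C@@]4(C)CCCC4(C)C)c(O)c2O)cc([C@@]5(C)CCCC5(C)C)c1OC | intermediate
26 | 3-{3,4-dihydroxy-5-[(1S)-1,2,2-trimethylcyclopentyl]benzyl}-4-methyl-6-[(1S)-1,2,2-trimethylcyclopentyl]benzene-1,2-diol (CNP0137546.1) | Cc1cc([C@@]2(C)CCCC2(C)C)c(O)c(O)c1Cc1cc(O)c(O)c([C@@]2(C)CCCC2(C)C)c1 | target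

**Step count and risks**

Total steps: 19. Longest linear sequence: 16 steps (steps 1–5, 9–14, 15–19).

Steps most likely to fail:

1. Step 16. The cycloaddition may stall at the crowded, trisubstituted diene while the dienophile polymerises at the temperature required. The fallback keeps the same two bonds but uses a dienophile at a higher oxidation level, and it sets out from diene 21. Dichlorovinylene carbonate F2 is not a catalogue reagent and would be made from ethylene carbonate by photochlorination to tetrachloroethylene carbonate F1 followed by zinc dechlorination. It is a more electron-poor dienophile that is known to add to 1,3-dienes. Its [4+2] adduct with 21, the dichloro carbonate cycloadduct F3, would be hydrolysed in aqueous dioxane with loss of CO2 and HCl to ene-dione 24, which tautomerises. The route is rejoined at catechol 25, and steps 17 and 18 are not needed.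

2. Step 15. The 2E geometry may erode through syn–anti interconversion of the dienylpalladium intermediate, the intermediate may undergo β-hydride elimination to a triene, or base-free transmetalation may be too slow. The fallback is a copper-catalysed SN2 coupling that never passes through a π-allyl species, and it sets out from boronate 20 and dienol 10. Bromodeboronation of 20 (CuBr2, MeOH–H2O, 80 °C) should give the aryl bromide F4, and magnesium in THF would convert it into the arylmagnesium bromide F5. Dienol 10 with PBr3 in Et2O at −20 °C should give the dienyl bromide F6, to be used at once. F5 and F6 with CuI (cat.) in THF at −30 °C should couple at the primary carbon with retention of geometry, and the route is rejoined at diene 21.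

3. Step 9. The β-hydroxyphosphonate may not collapse completely, the allyl anion may attack through its γ-carbon, or E-selectivity may be poor at the hindered aldehyde. The fallback sets out from aldehyde 7. Takai iodo-olefination (CHI3, CrCl2, THF, 0 °C) should give the (E)-vinyl iodide F7 selectively, and Stille coupling of F7 with tributyl(vinyl)stannane (Pd(PPh3)4 cat., DMF, 60 °C) retains the E geometry. The route is rejoined at diene 13.

**Further compounds**

F1 | step 16 | tetrachloroethylene carbonate (4,4,5,5-tetrachloro-1,3-dioxolan-2-one) | O=C1OC(Cl)(Cl)C(Cl)(Cl)O1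
F2 | step 16 | dichlorovinylene carbonate (4,5-dichloro-1,3-dioxol-2-one) | O=C1OC(Cl)=C(Cl)O1
F3 | step 16 | 3a,7a-dichloro-4-{3,4-dimethoxy-5-[(1S)-1,2,2-trimethylcyclopentyl]benzyl}-5-methyl-7-[(1R)-1,2,2-trimethylcyclopentyl]-3a,4,7,7a-tetrahydro-1,3-benzodioxol-2-one (diastereomer mixture) | COc1cc(CC2C(C)=CC([C@@]4(C)CCCC4(C)C)C3(Cl)OC(=O)OC23Cl)cc([C@@]5(C)CCCC5(C)C)c1OC
F4 | step 15 | 5-bromo-1,2-dimethoxy-3-[(1S)-1,2,2-trimethylcyclopentyl]benzene | COc1cc(Br)cc([C@@]2(C)CCCC2(C)C)c1OC
F5 | step 15 | {3,4-dimethoxy-5-[(1S)-1,2,2-trimethylcyclopentyl]phenyl}magnesium bromide | COc1cc([Mg]Br)cc([C@@]2(C)CCCC2(C)C)c1OC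
F6 | step 15 | (1R)-1-[(1E,3E)-5-bromo-3-methylpenta-1,3-dien-1-yl]-1,2,2-trimethylcyclopentane | BrC/C=C(C)/C=C/[C@@]1(C)CCCC1(C)C
F7 | step 9 | (1R)-1-[(E)-2-iodoethenyl]-1,2,2-trimethylcyclopentane | I/C=C/[C@@]1(C)CCCC1(C)C
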